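**Retrosynthetic overview**

1. Numbering (drimane): ring A = C1–C5 and C10, ring B = C5–C10, methyl groups on C4 (two), C8 and C10, C11 = the CH2 on C9; α is the face opposite the C10 methyl and "11-nor" means C11 is absent. The strategy rests on ring B: its C6 carbonyl, C7–H, C8 methyl, quaternary C10 methyl and C5–H are the substitution pattern of 2,6-dimethyl-1,4-benzoquinone (second carbonyl at C9), and C1–C4 with the C4 gem-dimethyl group is 4-methylpenta-1,3-diene.
2. Disconnections, backwards: C11–O aryl ether (Mitsunobu with isofraxidin); C9–C11 bond (vinylogous aldol of formaldehyde on the C6 dienol ether, from the α-face); the C9 oxygen, removed reductively as an ester; the C3 oxygen, from a 2α,3α-epoxide opened diaxially; the Diels–Alder adduct.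
3. Ring order: ring B is bought as the quinone; ring A is closed on it in step 1 by a catalytic enantioselective Diels–Alder reaction (bonds C1–C10 and C4–C5); the coumarin rings come with isofraxidin.
4. Stereocentres: C10 from the catalyst, C5 by epimerisation to the trans fusion, C3 from α-epoxidation and diaxial hydride opening, C9 from axial attack anti to the C10 methyl.

Key step: step 1

Assumption: the catalyst antipode is assigned from the usual pre-transition-state model (quinone on the convex face of boron, C5–H···O contact, diene on the face away from the catalyst body) as the (R)-diphenylprolinol-derived one; if the sense of induction is found to be opposite, the (S)-catalyst is used with no other change.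

**Step 1**
Reactants: 1 2,6-dimethyl-1,4-benzoquinone; 2 4-methylpenta-1,3-diene
Product: 3 cis-fused adduct, (4aR,8aS)-2,5,5,8a-tetramethyl-4a,5,8,8a-tetrahydronaphthalene-1,4-dione (11-nordrima-2,7-diene-6,9-dione with 5β-H and 10β-methyl)
Conditions: (R)-3,3-diphenyl-1-(o-tolyl)tetrahydro-1H,3H-pyrrolo[1,2-c][1,3,2]oxazaborole (20 mol%), HNTf2 (18 mol%), 2 (5 equiv), CH2Cl2, −78 → −20 °C
Reagents that add atoms: none
Why: The protonated oxazaborolidine binds the C6 carbonyl oxygen of 1 (the more basic oxygen, conjugated to both methyl groups, and the only one flanked by C–H bonds for the C–H···O contact to the catalyst), which makes C10 the most electrophilic carbon, and the diene adds in a concerted but strongly asynchronous [4+2] cycloaddition in which its unsubstituted terminus C1 (largest HOMO coefficient) leads onto C10 and the CMe2 terminus C4 closes onto C5. The closest known reaction type is the oxazaborolidinium-catalysed enantioselective Diels–Alder reaction of substituted 1,4-benzoquinones with simple 1,3-dienes. Ring A is closed by intermolecular [4+2] annulation onto the intact ring B, both new σ-bonds being formed suprafacially on each partner. The cis relation of H5 and the C10 methyl follows from suprafacial addition to the quinone C=C, and the absolute configuration of C10 and C5 is set by the catalyst, whose body and phenyl group cover one face of the bound C5=C10 bond. The step needs orientational selectivity, secured jointly by the catalyst site at the C6 oxygen and by the steric veto against joining CMe2 to the methyl-bearing carbon, and face selectivity, secured by the catalyst alone, since the two ring C=C bonds of 1 are homotopic (twofold axis through both carbonyls) and only their enantiotopic faces differ. The weak point is reactivity, because the cis-methyl group of 2 disfavours the s-cis conformer; excess diene and a high catalyst loading are meant to offset this.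

**Step 2**
Reactants: 3 cis-fused adduct
Product: 4 trans-fused dienedione, (4aS,8aS)-2,5,5,8a-tetramethyl-4a,5,8,8a-tetrahydronaphthalene-1,4-dione (5α-H, 10β-methyl)
Conditions: 1,8-diazabicyclo[5.4.0]undec-7-ene (DBU, 0.2 equiv), toluene, 25 °C
Reagents that add atoms: none
Why: Base-mediated epimerisation through the C5 enolate of the C6 ketone (C5–H is the only enolisable ring-fusion hydrogen, C10 being quaternary) should lead to the trans-fused dienedione, in which both ring B bonds are equatorial on ring A, as in the classical cis-to-trans isomerisation of angularly methylated quinone Diels–Alder adducts; C10 is untouched and now controls C5.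

**Step 3**
Reactants: 4 trans-fused dienedione
Product: 5 2α,3α-epoxy-11-nordrim-7-ene-6,9-dione (5α-H, 10β-methyl)
Conditions: 3-chloroperbenzoic acid (mCPBA, 1.2 equiv), CH2Cl2, 0 °C
Reagents that add atoms: 3-chloroperbenzoic acid (mCPBA), OOC(=O)c1cccc(Cl)c1
Why: Prilezhaev epoxidation should occur only at the electron-rich C2=C3 bond (the C7=C8 bond is deactivated by two carbonyls) and from the α-face, because the β-face is covered by the axial methyl groups on C10 and C4, so both new C–O bonds are α.

**Step 4**
Reactants: 5 epoxy dienedione
Product: 6 11-nordrim-7-ene-3α,6β,9β-triol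
Conditions: LiAlH4 (4 equiv), THF, 0 °C → reflux; aqueous work-up
Reagents that add atoms: none
Why: Hydride should open the epoxide in the trans-diaxial (Fürst–Plattner) sense at C2, the carbon remote from quaternary C4, to give the axial 3α-alcohol, and reduce both ketones in the 1,2-sense from the α-face (anti to the axial C4β and C10β methyls) as in the LiAlH4 reduction of quinone-adduct ene-diones to ene-diols; the C6 and C9 carbinol centres are temporary.

**Step 5**
Reactants: 6 triol; 7 isovaleryl chloride (3-methylbutanoyl chloride)
Product: 8 6β-hydroxy-11-nordrim-7-ene-3α,9β-diyl bis(3-methylbutanoate)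
Conditions: 7 (2.5 equiv), pyridine, 4-(dimethylamino)pyridine (10 mol%), CH2Cl2, 0 → 25 °C
Reagents that add atoms: none
Why: Nucleophile-catalysed acylation should esterify the 3α- and 9β-hydroxyls but leave the 6β-hydroxyl free, since it is 1,3-diaxial to the methyl groups on C4 and C10 (the situation of an 11β-hydroxy steroid); one ester is the isovalerate of the target, the other turns the C9 oxygen into a leaving group.

**Step 6**
Reactants: 8 diester alcohol
Product: 9 6-oxo-11-nordrim-7-ene-3α,9β-diyl bis(3-methylbutanoate)
Conditions: Dess–Martin periodinane (1.5 equiv), CH2Cl2, 0 → 25 °C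
Reagents that add atoms: none
Why: Dess–Martin oxidation of the only free alcohol (allylic, hindered, axial) should give the C6 enone without touching the esters or the C5 centre.

**Step 7**
Reactants: 9 γ-acyloxy enone
Product: 11 6-oxo-11-nordrim-8-en-3α-yl 3-methylbutanoate (C7 is CH2, C8=C9 double bond), via samarium dienolate 10 (not isolated)
Conditions: SmI2 (2.5 equiv), THF–MeOH, −78 °C
Reagents that add atoms: none
Why: This is the SmI2 reductive cleavage of a γ-acyloxy enone: two single-electron transfers to the enone expel the C9 carboxylate, and the trivalent-samarium dienolate should be protonated by methanol at its α-carbon C7 to give the deconjugated C8=C9 ketone, while the unactivated C3 ester is inert.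

**Step 8**
Reactants: 11 β,γ-unsaturated ketone
Product: 12 6-(tert-butyldimethylsilyloxy)-11-nordrima-6,8-dien-3α-yl 3-methylbutanoate
Conditions: tert-butyldimethylsilyl triflate (TBSOTf, 1.2 equiv), Et3N (2 equiv), CH2Cl2, −78 → 0 °C
Reagents that add atoms: tert-butyldimethylsilyl triflate, CC(C)(C)[Si](C)(C)OS(=O)(=O)C(F)(F)F
Why: Soft enolisation (silyl triflate and amine) should remove the doubly activated C7 hydrogen, α to the ketone and allylic, in preference to the hindered C5–H between two quaternary carbons, giving the linear 6-silyloxy-6,8-diene with the ester intact.

**Step 9**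
Reactants: 12 silyl dienol ether
Product: 13 11-hydroxy-6-oxo-9βH-drim-7-en-3α-yl 3-methylbutanoate (CH2OH on C9 α, cis to H5 and trans to the C10 methyl)
Conditions: 37% aq. HCHO (excess), Yb(OTf)3 (10 mol%), THF, 0 → 25 °C
Reagents that add atoms: formaldehyde, C=O
Why: In this vinylogous Mukaiyama aldol reaction (lanthanide-triflate-catalysed hydroxymethylation) the activated formaldehyde should be attacked by the γ-carbon C9 of the dienol ether, the terminus with the largest HOMO coefficient, the α-carbon C7 being screened by the neighbouring silyloxy group, and axially from the α-face, anti to the axial C10 methyl, so that C11 becomes α and H9 β; loss of the silyl group restores the C7=C8 enone.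

**Step 10**
Reactants: 13 hydroxy enone; 14 isofraxidin (7-hydroxy-6,8-dimethoxycoumarin)
Product: 15 11-(6,8-dimethoxy-2-oxo-2H-chromen-7-yloxy)-6-oxo-9βH-drim-7-en-3α-yl 3-methylbutanoate (target)
Conditions: PPh3 (1.5 equiv), diisopropyl azodicarboxylate (1.5 equiv), THF, 0 → 25 °C
Reagents that add atoms: none
Why: Mitsunobu etherification of the primary C11 alcohol with the acidic 7-hydroxycoumarin should form the C11–O–aryl bond under neutral conditions that leave the ester, the enone and all four stereocentres (none at the reacting carbon) untouched.

**Compound list**

1 | 2,6-dimethyl-1,4-benzoquinone | CC1=CC(=O)C=C(C)C1=O | starting material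
2 | 4-methylpenta-1,3-diene | C=CC=C(C)C | starting material
3 | cis-fused adduct, (4aR,8aS)-2,5,5,8a-tetramethyl-4a,5,8,8a-tetrahydronaphthalene-1,4-dione | O=C1C(C)=CC(=O)[C@@H]2C(C)(C)C=CC[C@]12C | intermediate
4 | trans-fused dienedione, (4aS,8aS)-isomer of 3 | O=C1C(C)=CC(=O)[C@H]2C(C)(C)C=CC[C@]12C | intermediate
5 | 2α,3α-epoxy-11-nordrim-7-ene-6,9-dione | O=C1C(C)=CC(=O)[C@H]2C(C)(C)[C@@H]3O[C@@H]3C[C@]12C | intermediate
6 | 11-nordrim-7-ene-3α,6β,9β-triol | O[C@H]1C(C)=C[C@@H](O)[C@H]2C(C)(C)[C@H](O)CC[C@]12C | intermediate
7 | isovaleryl chloride | CC(C)CC(=O)Cl | starting material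
8 | 6β-hydroxy-11-nordrim-7-ene-3α,9β-diyl bis(3-methylbutanoate) | CC(C)CC(=O)O[C@H]1C(C)=C[C@@H](O)[C@H]2C(C)(C)[C@H](OC(=O)CC(C)C)CC[C@]12C | intermediate
9 | 6-oxo-11-nordrim-7-ene-3α,9β-diyl bis(3-methylbutanoate) | CC(C)CC(=O)O[C@H]1C(C)=CC(=O)[C@H]2C(C)(C)[C@H](OC(=O)CC(C)C)CC[C@]12C | intermediate
10 | trivalent-samarium 6,8-dienolate of 11 (O–SmI2) | C1=C(C)C=C(O[Sm](I)I)[C@H]2C(C)(C)[C@H](OC(=O)CC(C)C)CC[C@]12C | intermediate
11 | 6-oxo-11-nordrim-8-en-3α-yl 3-methylbutanoate | C1=C(C)CC(=O)[C@H]2C(C)(C)[C@H](OC(=O)CC(C)C)CC[C@]12C | intermediate
12 | 6-(tert-butyldimethylsilyloxy)-11-nordrima-6,8-dien-3α-yl 3-methylbutanoate | C1=C(C)C=C(O[Si](C)(C)C(C)(C)C)[C@H]2C(C)(C)[C@H](OC(=O)CC(C)C)CC[C@]12C | intermediate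
13 | 11-hydroxy-6-oxo-9βH-drim-7-en-3α-yl 3-methylbutanoate | OC[C@@H]1C(C)=CC(=O)[C@H]2C(C)(C)[C@H](OC(=O)CC(C)C)CC[C@]12C | intermediate
14 | isofraxidin | COc1cc2ccc(=O)oc2c(OC)c1O | starting material
15 | CNP0279705.1 | COc1cc2ccc(=O)oc2c(OC)c1OC[C@@H]1C(C)=CC(=O)[C@H]2C(C)(C)[C@H](OC(=O)CC(C)C)CC[C@]12C | target

**Step count and risks**

Total steps: 10. Longest linear sequence: 10 steps (1 and 2 to 15); 7 and 14 are bought.

Steps most likely to fail:

Step 1. The cycloaddition may be slow because the cis-methyl group on the diene terminus disfavours the s-cis conformer. The strongly polarised complex may also leave the concerted path, the zwitterion collapsing to a cyclobutane or an ene-type product, and an uncatalysed background reaction would lower the enantiomeric purity. The fallback sets out from 1 and 2 and replaces catalytic enantiocontrol by a racemic cycloaddition and resolution. The two partners are combined without Lewis acid under about 12 kbar in CH2Cl2 at 25–40 °C, where the compact concerted transition state is favoured; this should give 3 together with the mirror-image cis adduct F1. Epimerisation as in step 2 then gives 4 together with the mirror-image trans dienedione F2, and the enantiomers are separated by preparative chromatography on amylose tris(3,5-dimethylphenylcarbamate). The route is rejoined at 4.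

Step 9. The electrophile may attack the α-carbon C7 instead of the γ-carbon C9, because C9 adjoins the quaternary C10, and the dienol ether may be protodesilylated before it reacts. The fallback sets out from 11 and uses a directed vinylogous aldol reaction of a metal dienolate held in a bowl-shaped Lewis acid. Ketone 11 is complexed with aluminium tris(2,6-diphenylphenoxide), Al(OC6H3Ph2)3 (2.2 equiv, toluene, −78 °C), and deprotonated at C7 with LiN(iPr)2 in THF. Monomeric formaldehyde (from cracked paraformaldehyde) is then added. The aryloxide ligands bury C7, so the aluminium dienolate should react at C9, again anti to the C10 methyl, and give 13 directly, without passing through 12. No new isolable compound is made (F0).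

Step 2. The position of the cis/trans equilibrium at the dienedione stage may not favour the trans fusion clearly, and prolonged base contact may enolise through the C8 methyl. The fallback sets out from 3 and sets C5 under kinetic instead of thermodynamic control. Me3SiOTf and Et3N in CH2Cl2 at 0 °C should convert 3 into the trimethylsilyl enol ether F3, in which C5 is planar. Fluoride-triggered protonation (Bu4NF, AcOH, THF, −78 °C) should then deliver the proton to C5 from the α-face, anti to the C10 methyl, and give 4, where the route is rejoined; the ketone is reduced two steps later, before it can re-equilibrate.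

**Further compounds**

F1 | step 1 | mirror-image cis adduct (enantiomer of 3) | O=C1C(C)=CC(=O)[C@H]2C(C)(C)C=CC[C@@]12C
F2 | step 1 | mirror-image trans dienedione (enantiomer of 4) | O=C1C(C)=CC(=O)[C@@H]2C(C)(C)C=CC[C@@]12C
F0 | step 9 | none | none
F3 | step 2 | trimethylsilyl enol ether of 3 (6-trimethylsilyloxy-11-nordrima-2,5,7-trien-9-one) | O=C1C(C)=CC(O[Si](C)(C)C)=C2C(C)(C)C=CC[C@]12C
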